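# Proposed total synthesis of CNP0495401.0 (a marchantin-type macrocyclic bis(bibenzyl)) by anodic halophenol macrocyclisation

## The problem

The target is a 19-membered macrocyclic bis(bibenzyl). Four benzene rings are held in one large ring by two diaryl ether oxygens (ring A–O–ring B and ring C–O–ring D) and two CH2CH2 bridges (ring B–ring C and ring D–ring A). Ring A is a phenol whose hydroxyl is ortho to the aryloxy carbon and para to the bridge, ring B is a plain meta-phenylene, and ring D is a para-phenylene. Ring C is 1,2,3-trioxygenated: the bridge is on C1, hydroxyls are on C3 and C4 (a catechol) and the ether oxygen is on C5. There is no stereocentre and no axial or planar chirality to control, so the difficulty lies in closing the large ring and in placing three adjacent oxygens on ring C. The free catechol and the ortho-aryloxyphenol of ring A are easily oxidised, so the hydroxyls must stay masked or latent until the end, and any halogen kept as a handle must survive the saturation of the bridges. The feature that opens the route is the C5–O bond of ring C, which lies ortho to the C4 hydroxyl and whose oxygen is that of a para-alkylphenol (ring D). This is the pattern left by oxidative coupling of two 2,6-dihalo-4-alkylphenols: one phenol keeps its hydroxyl, gains an aryloxy group at one ortho carbon and keeps a halogen at the other, here C3, where the second catechol hydroxyl is needed. For this to work, ring A must be a methyl ether and the two halophenols must differ, so that only ring C is oxidised and only ring D supplies the oxygen.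

## Retrosynthesis

**End game, 23 back to 18.** The target 23 is traced to its ring A methyl ether 22 (O–CH3 cut, BBr3 forward). Compound 22 is traced to 21, which still carries a benzyl ether on the C4 oxygen and two chlorines on ring D; one hydrogenolysis removes all three. The C3 hydroxyl of 21 is traced to the C3 bromine of benzyl ether 19 (borylation then oxidation), and 19 to the bromophenol 18. These cuts cost four ordinary steps and leave a macrocycle, 18, whose halogen pattern is exactly what an oxidative halophenol coupling delivers.

**Key disconnection, 18 back to 16.** The C5–O bond of ring C is cut, giving the open-chain diphenol 16 with a 2,6-dibromophenol (ring C) and a 2,6-dichlorophenol (ring D) at its ends. The neighbouring cuts are less attractive. Cutting either bond of the ring A–O–ring B ether needs an activating group the target does not have, and cutting a CH2CH2 bridge (Wittig or McMurry ring closure) does nothing for the oxygenation of ring C. This cut removes the macrocycle and solves the placement of the third ring C oxygen together. The forward reaction must oxidise ring C and not ring D or ring A, deliver the ring D oxygen to an ortho carbon, and favour ring closure over chain growth. It passes through dienone 17, which is reduced in the same vessel.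

**Ring B–ring C bridge, 16 back to 11 and 13.** Diphenol 16 comes from its bis(methoxymethyl) ether 15, and 15 from bis-stilbene 14 by diimide reduction, which spares C–Br and C–Cl where catalytic hydrogenation would not. The ring B–ring C double bond of 14 is cut by a Wittig disconnection into phosphonium salt 11 and aldehyde 13. Placing the phosphorus on the core means the halogenated partner is used as its aldehyde, one protection step from commercial 12, instead of four steps to a halobenzyl phosphonium salt.

**Ring A–ring D bridge, 11 back to 5 and 7.** Salt 11 is traced through bromide 10 and alcohol 9 to ester 8. The ring A–ring D double bond of 8 is cut the same way into phosphonium salt 5 and aldehyde 7. This arm is built first because the aldehyde of the core can be reduced beside the ester. The ring A salt can then be made with PPh3·HBr before any acid-labile group is present.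

**Ring A–O–ring B ether, 5 back to 1 and 2.** Salt 5 comes from alcohol 4 and aldehyde 3, and 3 from an Ullmann coupling of isovanillin 1 with methyl 3-bromobenzoate 2. Isovanillin already has the ring A pattern (free hydroxyl meta, methoxy para to the formyl carbon). The ester of 2 is a dormant second benzylic carbon that is clearly distinguished from the aldehyde.

**Halophenol aldehydes, 7 and 13 back to 6 and 12.** Each is the methoxymethyl ether of a commercial 3,5-dihalo-4-hydroxybenzaldehyde. The ether keeps the aldehyde electrophilic in the Wittig steps and comes off with acid without touching the halogens.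

## Roads not taken

**Alternative 1: nitro-activated SNAr closure at ring A.** The cut is the ring A carbon–oxygen bond of the ring A–O–ring B ether. In seco compound A2, ring A is a 3-fluoro-4-nitrophenyl unit and ring B carries a free phenol. Carbonate or fluoride base at high dilution would let the ring B phenoxide displace the fluoride ortho to nitro and give nitro macrocycle A1.

- Merits: nitro-activated SNAr is among the most dependable ways to close macrocyclic diaryl ethers. It needs no metal and no oxidant, and the catechol can travel as a stable dimethyl ether. In predictability of the ring closure it is better than the anodic closure of 16.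
- Weak points: the nitro group of A1 sits where the ring A hydroxyl belongs. It must be exchanged by reduction, diazotisation and hydrolysis on an electron-rich polyether, where azo coupling and reduction of the diazonium ion compete. The ring C–O–ring D ether must also be made beforehand by a separate Ullmann coupling on a hindered 3,4,5-trioxygenated ring.
- Comparison: the chosen plan has a less certain ring closure. Against that, it creates the ring C oxygen pattern in the closing step, uses four simple commercial aromatics, and needs no diazonium chemistry at the end.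

**Alternative 2: macrolactone contracted by nickel decarbonylation.** The cut is the ring B carbon–oxygen bond of the same ether, traced back to an ester. The 20-membered aryl ester A4 (ring B acyl, ring A oxygen) would be treated with zerovalent nickel, Ni(cod)2, and a chelating bis(dicyclohexylphosphine). Insertion into the acyl C–O bond, loss of CO and reductive elimination would contract it to the 19-membered tri-O-methyl ether A3.

- Merits: macrolactonisation is a robust way to close a large ring. A3 is a single BBr3 step from the target, which is the shortest end game of the four plans and clearly better than the four steps needed after 18.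
- Weak points: decarbonylative ether formation works best for aromatic esters of heteroaromatic acids. A plain benzoate of an ortho-methoxy phenol is at the edge of that scope. The reaction needs temperatures around 150 °C, and a ring contraction of a macrolactone by this means has no close analogy. The ring C–O–ring D ether again has to be made separately.
- Comparison: the chosen plan gives away step economy after the ring closure. In return its closing reaction belongs to a type already used to close diaryl ether macrocycles, so the route does not depend on extending a method beyond its known scope.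

**Alternative 3: pyrone–ynone Diels–Alder building ring D and the macrocycle.** The cut removes two carbon–carbon bonds of ring D. Heating seco compound A6, a 4-aryloxy-2-pyrone tethered to an ethynyl ketone, would join pyrone C3 to the terminal alkyne carbon and C6 to the acyl-bearing carbon. Loss of CO2 would give the macrocyclic aryl ketone A5.

- Merits: one step builds a benzene ring and the macrocycle. The polarity is matched, since the nucleophilic C3 of the alkoxypyrone meets the electrophilic terminus of the ynone, and CO2 loss makes the step irreversible. As a construction it is more convergent than the chosen plan.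
- Weak points: 2-pyrones are reluctant dienes and need high temperature. The bridged intermediate must form inside a 19-membered ring with a para-spanning tether. The terminal ynone, flanked by an acidic benzylic CH2, is prone to isomerisation and polymerisation under such heating. The ketone of A5 must then be removed, and three methyl ethers cleaved.
- Comparison: the chosen plan is longer in the assembly of 16. Each of its steps has a direct analogy, and the closure is an oxidation at room temperature, not a thermolysis of a fragile substrate.

Key step: step 13

## Route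

Remarks on the chemistry:
- The target has no stereocentre.
- Stilbenes 8, 9, 10, 11 and 14 are carried as E/Z mixtures, since both double bonds are saturated in step 11. Their SMILES are written without alkene geometry.
- Dienone 17 is racemic at its sp3 carbon, which is lost again in the same step.

Step 1
Reactants: 1 isovanillin (3-hydroxy-4-methoxybenzaldehyde); 2 methyl 3-bromobenzoate
Product: 3 methyl 3-(5-formyl-2-methoxyphenoxy)benzoate
Conditions: CuI (10 mol%), N,N-dimethylglycine hydrochloride (30 mol%), Cs2CO3, 1,4-dioxane, 90 °C
Reagents that add atoms: none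
Why: Ullmann diaryl ether synthesis; the phenoxide of 1 displaces bromide from the electron-poor aryl bromide under CuI/amino acid catalysis, and the aldehyde and methyl ester are inert to carbonate in dry dioxane.

Step 2
Reactants: 3 methyl 3-(5-formyl-2-methoxyphenoxy)benzoate
Product: 4 methyl 3-[5-(hydroxymethyl)-2-methoxyphenoxy]benzoate
Conditions: NaBH4, MeOH–THF, 0 °C
Reagents that add atoms: none
Why: Chemoselective borohydride reduction; the aldehyde is reduced far faster than the methyl benzoate at 0 °C.

Step 3
Reactants: 4 methyl 3-[5-(hydroxymethyl)-2-methoxyphenoxy]benzoate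
Product: 5 {4-methoxy-3-[3-(methoxycarbonyl)phenoxy]benzyl}triphenylphosphonium bromide
Conditions: PPh3·HBr, MeCN, reflux
Reagents that add atoms: triphenylphosphine hydrobromide, [Br-].[PH+](c1ccccc1)(c1ccccc1)c1ccccc1
Why: Direct conversion of a para-methoxybenzylic alcohol into its phosphonium salt; the acid ionises the activated alcohol and PPh3 captures the benzylic electrophile, and no acid-labile group is present at this stage.

Step 4
Reactants: 6 3,5-dichloro-4-hydroxybenzaldehyde
Product: 7 3,5-dichloro-4-(methoxymethoxy)benzaldehyde
Conditions: MOMCl, i-Pr2NEt, CH2Cl2, 0 °C to rt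
Reagents that add atoms: chloromethyl methyl ether, COCCl
Why: O-Alkylation of an acidic, hindered phenol with a very reactive alkoxymethyl chloride (methoxymethyl ether formation); masking the phenol keeps the aldehyde electrophilic for the Wittig step, and the ether later leaves with acid without touching C–Cl.

Step 5
Reactants: 5 {4-methoxy-3-[3-(methoxycarbonyl)phenoxy]benzyl}triphenylphosphonium bromide; 7 3,5-dichloro-4-(methoxymethoxy)benzaldehyde
Product: 8 methyl 3-(5-{2-[3,5-dichloro-4-(methoxymethoxy)phenyl]ethenyl}-2-methoxyphenoxy)benzoate (E/Z mixture)
Conditions: K2CO3, 18-crown-6 (cat.), CH2Cl2, reflux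
Reagents that add atoms: none
Why: Wittig olefination under solid–liquid phase-transfer conditions; the semi-stabilised benzylic ylide forms reversibly and adds to the aldehyde, while the methyl ester is not touched by carbonate and the alkene geometry is of no consequence.

Step 6
Reactants: 8 methyl 3-(5-{2-[3,5-dichloro-4-(methoxymethoxy)phenyl]ethenyl}-2-methoxyphenoxy)benzoate
Product: 9 [3-(5-{2-[3,5-dichloro-4-(methoxymethoxy)phenyl]ethenyl}-2-methoxyphenoxy)phenyl]methanol (E/Z mixture)
Conditions: i-Bu2AlH, CH2Cl2, −78 to 0 °C; aq. potassium sodium tartrate
Reagents that add atoms: none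
Why: Hydride reduction of an aryl ester to the benzylic alcohol; i-Bu2AlH leaves aryl chlorides, the acetal-type ether and the styrene double bond alone.

Step 7
Reactants: 9 [3-(5-{2-[3,5-dichloro-4-(methoxymethoxy)phenyl]ethenyl}-2-methoxyphenoxy)phenyl]methanol
Product: 10 5-{2-[3-(3-(bromomethyl)phenoxy)-4-methoxyphenyl]ethenyl}-1,3-dichloro-2-(methoxymethoxy)benzene (E/Z mixture)
Conditions: CBr4, PPh3, CH2Cl2, 0 °C
Reagents that add atoms: carbon tetrabromide, BrC(Br)(Br)Br
Why: Appel bromination; the neutral conditions preserve the methoxymethyl ether, which HBr-based reagents would cleave.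

Step 8
Reactants: 10 5-{2-[3-(3-(bromomethyl)phenoxy)-4-methoxyphenyl]ethenyl}-1,3-dichloro-2-(methoxymethoxy)benzene
Product: 11 [3-(5-{2-[3,5-dichloro-4-(methoxymethoxy)phenyl]ethenyl}-2-methoxyphenoxy)benzyl]triphenylphosphonium bromide (E/Z mixture)
Conditions: PPh3, toluene, 100 °C
Reagents that add atoms: triphenylphosphine, c1ccc(cc1)P(c1ccccc1)c1ccccc1
Why: SN2 quaternisation of PPh3 by a benzylic bromide; the salt separates from toluene and is freed of neutral impurities by washing.

Step 9
Reactants: 12 3,5-dibromo-4-hydroxybenzaldehyde
Product: 13 3,5-dibromo-4-(methoxymethoxy)benzaldehyde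
Conditions: MOMCl, i-Pr2NEt, CH2Cl2, 0 °C to rt
Reagents that add atoms: chloromethyl methyl ether, COCCl
Why: Methoxymethyl ether formation as in step 4; the acidic dibromophenol is alkylated readily despite its two ortho substituents.

Step 10
Reactants: 11 [3-(5-{2-[3,5-dichloro-4-(methoxymethoxy)phenyl]ethenyl}-2-methoxyphenoxy)benzyl]triphenylphosphonium bromide; 13 3,5-dibromo-4-(methoxymethoxy)benzaldehyde
Product: 14 1,3-dibromo-5-{2-[3-(5-{2-[3,5-dichloro-4-(methoxymethoxy)phenyl]ethenyl}-2-methoxyphenoxy)phenyl]ethenyl}-2-(methoxymethoxy)benzene (E/Z mixture at both double bonds)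
Conditions: K2CO3, 18-crown-6 (cat.), CH2Cl2, reflux
Reagents that add atoms: none
Why: Second Wittig olefination under the conditions of step 5; aryl bromides and chlorides are inert to the ylide and to carbonate.

Step 11
Reactants: 14 bis-stilbene (1,3-dibromo-5-{2-[3-(5-{2-[3,5-dichloro-4-(methoxymethoxy)phenyl]ethenyl}-2-methoxyphenoxy)phenyl]ethenyl}-2-(methoxymethoxy)benzene)
Product: 15 1,3-dibromo-5-{2-[3-(5-{2-[3,5-dichloro-4-(methoxymethoxy)phenyl]ethyl}-2-methoxyphenoxy)phenyl]ethyl}-2-(methoxymethoxy)benzene
Conditions: TsNHNH2 (excess, in portions), NaOAc, DME–H2O, reflux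
Reagents that add atoms: none
Why: Diimide reduction; diimide released from the sulfonyl hydrazide transfers two hydrogens to each stilbene double bond in a concerted syn addition and leaves C–Br and C–Cl intact, which hydrogenation over palladium would not, while NaOAc buffers the sulfinic acid so the acetal ethers survive.

Step 12
Reactants: 15 1,3-dibromo-5-{2-[3-(5-{2-[3,5-dichloro-4-(methoxymethoxy)phenyl]ethyl}-2-methoxyphenoxy)phenyl]ethyl}-2-(methoxymethoxy)benzene
Product: 16 2,6-dibromo-4-{2-[3-(5-{2-[3,5-dichloro-4-hydroxyphenyl]ethyl}-2-methoxyphenoxy)phenyl]ethyl}phenol (seco diphenol)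
Conditions: HCl (3 M aq.), MeOH–THF, 50 °C
Reagents that add atoms: none
Why: Acid-catalysed acetal methanolysis removes both methoxymethyl groups; aryl halides, the methyl ether and the diaryl ether are unaffected.

Step 13
Reactants: 16 2,6-dibromo-4-{2-[3-(5-{2-[3,5-dichloro-4-hydroxyphenyl]ethyl}-2-methoxyphenoxy)phenyl]ethyl}phenol
Product: 18 macrocyclic bromo dichloro diaryl ether (19-membered ring; ring C 3-bromo-4-hydroxy-5-aryloxy; ring D 2,6-dichloro-1,4-phenylene ether; ring A methyl ether), via macrocyclic bromodienone 17 (not isolated)
Conditions: constant-current electrolysis (glassy-carbon anode, Pt cathode, undivided cell, ca. 2 F/mol), LiClO4 (0.1 M), MeOH, rt, ca. 1 mM; then Zn dust, AcOH, rt, same vessel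
Reagents that add atoms: none
Why: Anodic oxidation takes two electrons and a proton from the ring C dibromophenol of 16, the phenol of lower oxidation potential, to give a phenoxonium ion or its phenoxyl radical forerunner, and the hydroxyl of the ring D dichlorophenol adds to one of its bromine-bearing ortho carbons to give the 6-aryloxy-2,6-dibromocyclohexa-2,4-dienone 17; zinc in acetic acid then cleaves the C(sp3)–Br bond reductively and the ring rearomatises to 18. The closest known reaction type is the anodic or Tl(NO3)3-mediated coupling of 2,6-dihalo-4-alkylphenols to ortho-aryloxyphenols, which has served to close macrocyclic diaryl ethers of the isodityrosine family. The ring closed is the 19-membered macrocycle, formed end to end by C–O bond formation (a macro-etherification) at about 1 mM; three meta-phenylene units, one para-phenylene unit and two flexible CH2CH2 hinges let the ends meet without transannular strain. The only new stereocentre, the sp3 carbon of 17, forms as a racemate under no control and is erased by the reduction, so 18 is achiral. Which phenol is oxidised depends on the lower potential of the dibromophenol relative to the dichlorophenol and to the ring A methyl ether, and the charge is limited to about 2 F/mol. Regioselectivity follows from the substitution pattern: both para positions carry the bridges, every ortho position carries a halogen (which disfavours C–C coupling), and the two ortho carbons of ring C are equivalent, so one constitution results. Capture of the oxidised ring by methanol at the para carbon gives a quinol ether that zinc returns to the phenol, so this diversion costs conversion but not material. Once cyclised, the material is a dienone without a free phenol and is shielded from further oxidation until zinc is added.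

Step 14
Reactants: 18 macrocyclic bromo dichloro diaryl ether
Product: 19 O-benzyl ether of 18 (ring C 3-bromo-4-benzyloxy-5-aryloxy)
Conditions: BnBr, K2CO3, DMF, 60 °C
Reagents that add atoms: benzyl bromide, BrCc1ccccc1
Why: Williamson etherification of the only free hydroxyl, an acidic phenol flanked by bromine and aryloxy; the benzyl group protects it during the palladium step and is removed in step 16 together with the chlorines.

Step 15
Reactants: 19 O-benzyl ether of 18
Product: 21 macrocyclic phenol (ring C 3-hydroxy-4-benzyloxy-5-aryloxy; ring D dichloro; ring A methyl ether), via pinacol boronate 20 (not isolated)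
Conditions: B2pin2, PdCl2(dppf) (5 mol%), KOAc, 1,4-dioxane, 90 °C; then H2O2 (30% aq.), NaOH, THF, 0 °C to rt
Reagents that add atoms: bis(pinacolato)diboron, CC1(C)OB(OC1(C)C)B1OC(C)(C)C(C)(C)O1 (boron of 20); hydrogen peroxide, OO (hydroxyl oxygen of 21)
Why: Miyaura borylation followed by peroxide oxidation of the arylboronate (1,2-shift of the aryl group from boron to oxygen); zerovalent palladium with dppf inserts into the C–Br bond much faster than into the two doubly ortho-substituted C–Cl bonds, so only C3 of ring C is converted to C–OH.

Step 16
Reactants: 21 macrocyclic phenol with benzyl ether and two chlorines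
Product: 22 ring A mono-O-methyl ether of the target (ring C free catechol; ring D unsubstituted para-phenylene)
Conditions: H2 (1 atm), Pd/C (10%), NaOAc, MeOH–EtOAc, rt
Reagents that add atoms: none
Why: Catalytic hydrogenolysis; the O-benzyl bond and both aryl C–Cl bonds are cleaved on Pd/C with NaOAc as the acceptor for HCl, and the diaryl ethers and the methyl ether are stable.

Step 17
Reactants: 22 ring A mono-O-methyl ether of the target
Product: 23 target CNP0495401.0 (macrocyclic bis(bibenzyl) triphenol)
Conditions: BBr3, CH2Cl2, −78 to 0 °C; then H2O
Reagents that add atoms: none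
Why: BBr3 demethylation (Lewis acid complexation of the ether oxygen, then bromide attack on the methyl group); diaryl ethers are not cleaved at this temperature and aqueous work-up hydrolyses the aryl borates to the free triphenol.

## Compound list

1 | isovanillin (3-hydroxy-4-methoxybenzaldehyde) | COc1ccc(C=O)cc1O | starting material
2 | methyl 3-bromobenzoate | COC(=O)c1cccc(Br)c1 | starting material
3 | methyl 3-(5-formyl-2-methoxyphenoxy)benzoate | COC(=O)c1cccc(Oc2cc(C=O)ccc2OC)c1 | intermediate
4 | methyl 3-[5-(hydroxymethyl)-2-methoxyphenoxy]benzoate | COC(=O)c1cccc(Oc2cc(CO)ccc2OC)c1 | intermediate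
5 | {4-methoxy-3-[3-(methoxycarbonyl)phenoxy]benzyl}triphenylphosphonium bromide | COC(=O)c1cccc(Oc2cc(C[P+](c3ccccc3)(c3ccccc3)c3ccccc3)ccc2OC)c1.[Br-] | intermediate
6 | 3,5-dichloro-4-hydroxybenzaldehyde | O=Cc1cc(Cl)c(O)c(Cl)c1 | starting material
7 | 3,5-dichloro-4-(methoxymethoxy)benzaldehyde | COCOc1c(Cl)cc(C=O)cc1Cl | intermediate
8 | methyl 3-(5-{2-[3,5-dichloro-4-(methoxymethoxy)phenyl]ethenyl}-2-methoxyphenoxy)benzoate, E/Z mixture | COC(=O)c1cccc(Oc2cc(C=Cc3cc(Cl)c(OCOC)c(Cl)c3)ccc2OC)c1 | intermediate
9 | [3-(5-{2-[3,5-dichloro-4-(methoxymethoxy)phenyl]ethenyl}-2-methoxyphenoxy)phenyl]methanol, E/Z mixture | OCc1cccc(Oc2cc(C=Cc3cc(Cl)c(OCOC)c(Cl)c3)ccc2OC)c1 | intermediate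
10 | 5-{2-[3-(3-(bromomethyl)phenoxy)-4-methoxyphenyl]ethenyl}-1,3-dichloro-2-(methoxymethoxy)benzene, E/Z mixture | BrCc1cccc(Oc2cc(C=Cc3cc(Cl)c(OCOC)c(Cl)c3)ccc2OC)c1 | intermediate
11 | [3-(5-{2-[3,5-dichloro-4-(methoxymethoxy)phenyl]ethenyl}-2-methoxyphenoxy)benzyl]triphenylphosphonium bromide, E/Z mixture | COCOc1c(Cl)cc(C=Cc2ccc(OC)c(Oc3cccc(C[P+](c4ccccc4)(c4ccccc4)c4ccccc4)c3)c2)cc1Cl.[Br-] | intermediate
12 | 3,5-dibromo-4-hydroxybenzaldehyde | O=Cc1cc(Br)c(O)c(Br)c1 | starting material
13 | 3,5-dibromo-4-(methoxymethoxy)benzaldehyde | COCOc1c(Br)cc(C=O)cc1Br | intermediate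
14 | bis-stilbene: 1,3-dibromo-5-{2-[3-(5-{2-[3,5-dichloro-4-(methoxymethoxy)phenyl]ethenyl}-2-methoxyphenoxy)phenyl]ethenyl}-2-(methoxymethoxy)benzene, E/Z mixture at both double bonds | COCOc1c(Cl)cc(C=Cc2ccc(OC)c(Oc3cccc(C=Cc4cc(Br)c(OCOC)c(Br)c4)c3)c2)cc1Cl | intermediate
15 | bis(bibenzyl) bis(methoxymethyl) ether: 1,3-dibromo-5-{2-[3-(5-{2-[3,5-dichloro-4-(methoxymethoxy)phenyl]ethyl}-2-methoxyphenoxy)phenyl]ethyl}-2-(methoxymethoxy)benzene | COCOc1c(Cl)cc(CCc2ccc(OC)c(Oc3cccc(CCc4cc(Br)c(OCOC)c(Br)c4)c3)c2)cc1Cl | intermediate
16 | seco diphenol: 2,6-dibromo-4-{2-[3-(5-{2-[3,5-dichloro-4-hydroxyphenyl]ethyl}-2-methoxyphenoxy)phenyl]ethyl}phenol | COc1ccc(CCc2cc(Cl)c(O)c(Cl)c2)cc1Oc1cccc(CCc2cc(Br)c(O)c(Br)c2)c1 | intermediate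
17 | macrocyclic bromodienone: ring C as a 2,6-dibromocyclohexa-2,4-dienone whose C6 carries the ring D aryloxy oxygen, racemic at C6 | COc1ccc2cc1Oc1cccc(c1)CCC1=CC(Br)(Oc3c(Cl)cc(cc3Cl)CC2)C(=O)C(Br)=C1 | intermediate
18 | macrocyclic bromo dichloro diaryl ether: 19-membered ring, ring C 3-bromo-4-hydroxy-5-aryloxy, ring D 2,6-dichloro, ring A methyl ether | COc1ccc2cc1Oc1cccc(c1)CCc1cc(Br)c(O)c(c1)Oc1c(Cl)cc(cc1Cl)CC2 | intermediate
19 | O-benzyl ether of 18: ring C 3-bromo-4-benzyloxy-5-aryloxy | COc1ccc2cc1Oc1cccc(c1)CCc1cc(Br)c(OCc3ccccc3)c(c1)Oc1c(Cl)cc(cc1Cl)CC2 | intermediate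
20 | pinacol boronate: ring C 3-(4,4,5,5-tetramethyl-1,3,2-dioxaborolan-2-yl)-4-benzyloxy-5-aryloxy | COc1ccc2cc1Oc1cccc(c1)CCc1cc(B3OC(C)(C)C(C)(C)O3)c(OCc3ccccc3)c(c1)Oc1c(Cl)cc(cc1Cl)CC2 | intermediate
21 | macrocyclic phenol: ring C 3-hydroxy-4-benzyloxy-5-aryloxy, ring D 2,6-dichloro, ring A methyl ether | COc1ccc2cc1Oc1cccc(c1)CCc1cc(O)c(OCc3ccccc3)c(c1)Oc1c(Cl)cc(cc1Cl)CC2 | intermediate
22 | ring A mono-O-methyl ether of the target: ring C catechol, ring D para-phenylene | COc1ccc2cc1Oc1cccc(c1)CCc1cc(O)c(O)c(c1)Oc1ccc(cc1)CC2 | intermediate
23 | CNP0495401.0, macrocyclic bis(bibenzyl) triphenol | Oc1ccc2cc1Oc1cccc(c1)CCc1cc(O)c(O)c(c1)Oc1ccc(cc1)CC2 | target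

## Step count and risk

Total: 17 steps. Longest linear sequence: 15 steps (steps 1–3, 5–8 and 10–17, from 1 or 2 to 23).

**Step 13 (key step).** Three things are most likely to go wrong:
- chain growth by intermolecular coupling in place of ring closure, because nothing in 16 folds the two ends together;
- capture of the oxidised ring C by methanol at an ortho carbon in place of the hindered, weakly nucleophilic ring D hydroxyl;
- loss of site selectivity if the potentials of the two halophenols lie too close.

Replacing the anode by Tl(NO3)3 in methanol followed by zinc would be tried first, but that is only a change of oxidant. The fallback proper closes the same ring C–O–ring D bond by an intramolecular Ullmann etherification on a halogen-free ring D. It sets out from 5 and comes back at 23: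

- Salt 5 is condensed (K2CO3, 18-crown-6, CH2Cl2) with commercial 4-(methoxymethoxy)benzaldehyde F1 to give stilbene ester F2.
- i-Bu2AlH gives alcohol F3, CBr4/PPh3 gives bromide F4, and PPh3 gives phosphonium salt F5.
- Wittig reaction of F5 with commercial 3-bromo-4,5-dimethoxybenzaldehyde F6 gives bis-stilbene F7, and diimide reduction gives bis(bibenzyl) F8.
- HCl in methanol frees the ring D phenol to give seco bromo phenol F9.
- CuI, N,N-dimethylglycine hydrochloride and Cs2CO3 in dioxane at about 2 mM close the macrocycle by displacement of the ring C bromide to give the tri-O-methyl ether F10 (the same compound as A3).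
- BBr3 cleaves the three methyl ethers to 23.

**Step 15.** Protodebromination may compete with borylation at a C–Br bond crowded by the neighbouring benzyloxy group, and slow oxidative addition there gives the catalyst time to attack the C–Cl bonds. The fallback avoids palladium and sets out from 19, coming back at 21. Bromine–lithium exchange with n-BuLi in THF at −78 °C (much faster than any reaction at C–Cl) gives aryllithium F11. Trapping with B(OMe)3 gives dimethyl boronate F12, which H2O2/NaOH oxidises to 21.

**Step 16.** Hydrodechlorination may stop after the first chlorine, since the second C–Cl bond is shielded by the diaryl ether, and the catalyst may be slowed by chloride. The fallback separates the two tasks and sets out from 21, coming back at 23. Hydride-transfer dechlorination with Pd(OAc)2, polymethylhydrosiloxane and aqueous KF in THF removes both chlorines but keeps the benzyl ether, giving F13. BBr3 then cleaves the benzyl and the methyl ether together to give 23.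

**Step 11.** Saturation of two conjugated, electron-rich stilbene double bonds may remain incomplete, because diimide disproportionates faster than it reduces them, and partly reduced material would be hard to separate. The fallback runs from 14 to 15 by catalytic hydrogenation over a sulfide-poisoned catalyst (Pd/C with Ph2S, H2, EtOAc) or with homogeneous RhCl(PPh3)3. Both saturate alkenes without cleaving aryl halides, and no new compound is made.

## Further compounds

F1 | step 13 | 4-(methoxymethoxy)benzaldehyde | COCOc1ccc(C=O)cc1
F2 | step 13 | methyl 3-(2-methoxy-5-{2-[4-(methoxymethoxy)phenyl]ethenyl}phenoxy)benzoate, E/Z mixture | COC(=O)c1cccc(Oc2cc(C=Cc3ccc(OCOC)cc3)ccc2OC)c1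
F3 | step 13 | [3-(2-methoxy-5-{2-[4-(methoxymethoxy)phenyl]ethenyl}phenoxy)phenyl]methanol, E/Z mixture | OCc1cccc(Oc2cc(C=Cc3ccc(OCOC)cc3)ccc2OC)c1
F4 | step 13 | 1-(bromomethyl)-3-(2-methoxy-5-{2-[4-(methoxymethoxy)phenyl]ethenyl}phenoxy)benzene, E/Z mixture | BrCc1cccc(Oc2cc(C=Cc3ccc(OCOC)cc3)ccc2OC)c1
F5 | step 13 | [3-(2-methoxy-5-{2-[4-(methoxymethoxy)phenyl]ethenyl}phenoxy)benzyl]triphenylphosphonium bromide, E/Z mixture | COCOc1ccc(C=Cc2ccc(OC)c(Oc3cccc(C[P+](c4ccccc4)(c4ccccc4)c4ccccc4)c3)c2)cc1.[Br-]
F6 | step 13 | 3-bromo-4,5-dimethoxybenzaldehyde | COc1cc(C=O)cc(Br)c1OC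
F7 | step 13 | bis-stilbene with ring C 3-bromo-4,5-dimethoxy and ring D 4-(methoxymethoxy), E/Z mixture at both double bonds | COCOc1ccc(C=Cc2ccc(OC)c(Oc3cccc(C=Cc4cc(Br)c(OC)c(OC)c4)c3)c2)cc1
F8 | step 13 | bis(bibenzyl) with ring C 3-bromo-4,5-dimethoxy and ring D 4-(methoxymethoxy) | COCOc1ccc(CCc2ccc(OC)c(Oc3cccc(CCc4cc(Br)c(OC)c(OC)c4)c3)c2)cc1
F9 | step 13 | seco bromo phenol: 4-{2-[3-(3-{2-[3-bromo-4,5-dimethoxyphenyl]ethyl}phenoxy)-4-methoxyphenyl]ethyl}phenol | Oc1ccc(CCc2ccc(OC)c(Oc3cccc(CCc4cc(Br)c(OC)c(OC)c4)c3)c2)cc1
F10 | step 13 | tri-O-methyl ether of the target | COc1ccc2cc1Oc1cccc(c1)CCc1cc(OC)c(OC)c(c1)Oc1ccc(cc1)CC2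
F11 | step 15 | aryllithium from 19 (lithium in place of the ring C bromine) | COc1ccc2cc1Oc1cccc(c1)CCc1cc([Li])c(OCc3ccccc3)c(c1)Oc1c(Cl)cc(cc1Cl)CC2
F12 | step 15 | dimethyl arylboronate (B(OMe)2 in place of the ring C bromine of 19) | COc1ccc2cc1Oc1cccc(c1)CCc1cc(B(OC)OC)c(OCc3ccccc3)c(c1)Oc1c(Cl)cc(cc1Cl)CC2
F13 | step 16 | dechlorinated benzyl ether: ring C 3-hydroxy-4-benzyloxy-5-aryloxy, ring D para-phenylene, ring A methyl ether | COc1ccc2cc1Oc1cccc(c1)CCc1cc(O)c(OCc3ccccc3)c(c1)Oc1ccc(cc1)CC2
F0 | step 11 | none | none
A1 | alternative 1 | macrocyclic nitro diaryl ether | [O-][N+](=O)c1ccc2cc1Oc1cccc(c1)CCc1cc(OC)c(OC)c(c1)Oc1ccc(cc1)CC2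
A2 | alternative 1 | seco fluoronitroarene with free ring B phenol | [O-][N+](=O)c1ccc(CCc2ccc(Oc3cc(CCc4cccc(O)c4)cc(OC)c3OC)cc2)cc1F
A3 | alternative 2 | tri-O-methyl ether of the target | COc1ccc2cc1Oc1cccc(c1)CCc1cc(OC)c(OC)c(c1)Oc1ccc(cc1)CC2
A4 | alternative 2 | 20-membered macrocyclic aryl ester (ring B acyl, ring A oxygen) | COc1ccc2cc1OC(=O)c1cccc(c1)CCc1cc(OC)c(OC)c(c1)Oc1ccc(cc1)CC2
A5 | alternative 3 | macrocyclic aryl ketone, carbonyl on the bridge carbon next to ring D | COc1ccc2cc1Oc1cccc(c1)CCc1cc(OC)c(OC)c(c1)Oc1ccc(cc1)C(=O)C2
A6 | alternative 3 | seco 4-aryloxy-2-pyrone ethynyl ketone | C#CC(=O)Cc1ccc(OC)c(Oc2cccc(CCc3cc(OC)c(OC)c(Oc4ccoc(=O)c4)c3)c2)c1
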